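The cyclobutane (C1, C2, C2a, C7a of the cyclobuta[a]indene core) carries the disconnection. The acyl-bearing C7a and the catechol-bearing C2 sit 1,3 across this ring, so the C7a–C2 diagonal can be the central bond of a bicyclo[1.1.0]butane carboxylate. In one flask a chiral dirhodium catalyst converts a styrenyl α-diazo ester into that bicyclobutane (C7a–C2a bond, C2a configuration), an arylcopper reagent opens it at C2, and protonation sets C7a. The precursor is tert-butyl (E)-2-diazo-5-(3,5-dimethoxyphenyl)-3,3-dimethylpent-4-enoate. Friedel–Crafts closure of the five-membered ring (C7–C6a) and late prenylation at C3 complete the target.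

Key step: step 6

Assumption: locants are those of 2,2a,7,7a-tetrahydro-1H-cyclobuta[a]indene (C1 CMe2, C2 CH–aryl, C2a/C7a fusion CH, C7 CH2, C3 prenyl, C4 OMe, C6 OH); the Rh2(NTTL)4 enantiomer that furnishes bicyclobutane 10 from the gem-dimethyl substrate is the one used in step 6.

**Step 1**
Reactants: 1 3,3-dimethylpent-4-enoic acid
Product: 2 tert-butyl 3,3-dimethylpent-4-enoate
Conditions: tert-butyl 2,2,2-trichloroacetimidate, BF3·OEt2 (cat.), cyclohexane–CH2Cl2, rt
Reagents that add atoms: tert-butyl 2,2,2-trichloroacetimidate CC(C)(C)OC(=N)C(Cl)(Cl)Cl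
Why: Acid-catalysed trichloroacetimidate esterification is a mild standard route to tert-butyl esters and leaves the vinyl group alone; the tert-butyl ester is chosen because bulky esters are the ones proven in dirhodium bicyclobutanation and can later be removed by acid without epimerising C7a.

**Step 2**
Reactants: 2 tert-butyl 3,3-dimethylpent-4-enoate; 3 1-bromo-3,5-dimethoxybenzene
Product: 4 tert-butyl (E)-5-(3,5-dimethoxyphenyl)-3,3-dimethylpent-4-enoate
Conditions: Pd(OAc)2 (cat.), P(o-tol)3, Et3N, DMF, 100 °C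
Reagents that add atoms: none
Why: In this Mizoroki–Heck arylation the quaternary allylic carbon directs the aryl group to the terminal alkene carbon and, having no hydrogen, allows β-hydride elimination only toward the conjugated (E)-styrene, so no alkene migration is possible.

**Step 3**
Reactants: 4 tert-butyl (E)-5-(3,5-dimethoxyphenyl)-3,3-dimethylpent-4-enoate
Product: 6 tert-butyl (E)-2-diazo-5-(3,5-dimethoxyphenyl)-3,3-dimethylpent-4-enoate, via trifluoroacetyl ester 5 (not isolated)
Conditions: LDA, THF, −78 °C; CF3CO2CH2CF3; 5% HCl work-up; then 4-acetamidobenzenesulfonyl azide, Et3N, H2O (1 equiv), MeCN, rt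
Reagents that add atoms: 2,2,2-trifluoroethyl trifluoroacetate FC(F)(F)COC(=O)C(F)(F)F (its CF3CO group is in 5 only); 4-acetamidobenzenesulfonyl azide CC(=O)Nc1ccc(cc1)S(=O)(=O)N=[N+]=[N-]
Why: Crossed Claisen trifluoroacetylation of the ester enolate activates the α-carbon for Regitz diazo transfer, after which the trifluoroacetyl group leaves as the N-sulfonyl trifluoroacetamide (detrifluoroacetylative diazo transfer).

**Step 4**
Reactants: 7 4-bromocatechol
Product: 8 4-bromo-1,2-diisopropoxybenzene
Conditions: 2-bromopropane, K2CO3, DMF, 60 °C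
Reagents that add atoms: 2-bromopropane CC(C)Br
Why: Williamson etherification of both phenols gives isopropyl ethers, which tolerate Grignard formation, protic acid and MgI2 and are cleaved by BCl3 in preference to an aryl methyl ether.

**Step 5**
Reactants: 8 4-bromo-1,2-diisopropoxybenzene
Product: 9 (3,4-diisopropoxyphenyl)magnesium bromide
Conditions: Mg turnings, I2 (cat.), THF, reflux
Reagents that add atoms: magnesium [Mg]
Why: Direct magnesium insertion into the aryl bromide (Grignard formation) is unaffected by the two ether groups.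

**Step 6**
Reactants: 6 tert-butyl (E)-2-diazo-5-(3,5-dimethoxyphenyl)-3,3-dimethylpent-4-enoate; 9 (3,4-diisopropoxyphenyl)magnesium bromide
Product: 12 tert-butyl (1S,2S,3S)-3-(3,4-diisopropoxyphenyl)-2-(3,5-dimethoxyphenyl)-4,4-dimethylcyclobutane-1-carboxylate, via bicyclobutane ester 10 (not isolated), via magnesium enolate 11 (not isolated)
Conditions: Rh2(NTTL)4 (0.5 mol %, antipode giving (1R,2R,3R)-10), PhMe, −78 °C; then 9, CuBr·SMe2 (30 mol %), PBu3, THF, −78 °C → rt; then BHT, THF, −78 °C; H2O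
Reagents that add atoms: none
Why: Dirhodium-carbene formation at C7a and intramolecular [2+1] addition to the (E)-styrenyl alkene closes the four-membered ring through the new C7a–C2a bond, with a transient C7a–C2 bond completing bicyclobutane 10, after which copper-catalysed homoconjugate (strain-release) addition of the aryl Grignard breaks that central bond and forms C2–aryl. The closest known reaction type is the chiral dirhodium carboxylate-catalysed bicyclobutanation of 2-diazo-5-arylpent-4-enoates coupled in one flask with copper-catalysed Grignard opening and enolate trapping; the CMe2 bridge is the new variable. C2a is set by the catalyst, which selects the alkene face, while the E geometry places ring A exo on the bicyclobutane (stereospecific syn addition). C2 is set by the substrate: the arylcopper enters at the unsubstituted bridgehead from the concave side, in line with the breaking central bond, so the new aryl lies trans to the exo ring-A aryl. C7a is set by kinetic protonation of the ester enolate with the hindered phenol on the face remote from the adjacent ring-A aryl, giving the 1,2-cis ester. The step needs cyclopropanation to outrun other carbene pathways and attack at C2 instead of C7a: the quaternary C1 removes any β-hydrogen and favours ring closure, and the ester polarises the central bond so that C2 is the electrophilic terminus.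

**Step 7**
Reactants: 12 tert-butyl (1S,2S,3S)-3-(3,4-diisopropoxyphenyl)-2-(3,5-dimethoxyphenyl)-4,4-dimethylcyclobutane-1-carboxylate
Product: 14 (2S,2aS,7aS)-2-(3,4-diisopropoxyphenyl)-4,6-dimethoxy-1,1-dimethyl-1,2,2a,7a-tetrahydro-7H-cyclobuta[a]inden-7-one, via carboxylic acid 13 (not isolated)
Conditions: TFA, Et3SiH, CH2Cl2, rt; evaporate (PhMe azeotrope); then TFAA, CH2Cl2, 0 °C → rt
Reagents that add atoms: none
Why: Acidolysis of the tert-butyl ester (cation trapped by the silane) frees the acid without exposing C7a to base, and its mixed trifluoroacetic anhydride acylates C6a, which is ortho to one methoxy and para to the other, in an intramolecular Friedel–Crafts acylation that only the cis acid can undergo, so the ring fusion is cis.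

**Step 8**
Reactants: 14 (2S,2aS,7aS)-2-(3,4-diisopropoxyphenyl)-4,6-dimethoxy-1,1-dimethyl-1,2,2a,7a-tetrahydro-7H-cyclobuta[a]inden-7-one
Product: 15 (2S,2aS,7aS)-2-(3,4-diisopropoxyphenyl)-6-hydroxy-4-methoxy-1,1-dimethyl-1,2,2a,7a-tetrahydro-7H-cyclobuta[a]inden-7-one
Conditions: MgI2·OEt2, PhMe, 80 °C; aqueous work-up
Reagents that add atoms: none
Why: Magnesium held between the C7 carbonyl and the peri C6 methoxy oxygen exposes only that methyl group to SN2 attack by iodide (chelation-controlled demethylation), so the C4 methoxy and the isopropyl ethers, which cannot chelate to the ketone, should remain.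

**Step 9**
Reactants: 15 (2S,2aS,7aS)-2-(3,4-diisopropoxyphenyl)-6-hydroxy-4-methoxy-1,1-dimethyl-1,2,2a,7a-tetrahydro-7H-cyclobuta[a]inden-7-one
Product: 16 (2S,2aR,7aS)-2-(3,4-diisopropoxyphenyl)-4-methoxy-1,1-dimethyl-2,2a,7,7a-tetrahydro-1H-cyclobuta[a]inden-6-ol
Conditions: Et3SiH, TFA, rt → 40 °C
Reagents that add atoms: none
Why: Ionic hydrogenation (silane–acid reduction of an electron-rich aryl ketone) delivers two hydrides through the 2-hydroxy-4-methoxybenzylic cation at C7, whose skeletal shifts would lead only to bridged or benzocyclobutene cations and are therefore not expected.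

**Step 10**
Reactants: 16 (2S,2aR,7aS)-2-(3,4-diisopropoxyphenyl)-4-methoxy-1,1-dimethyl-2,2a,7,7a-tetrahydro-1H-cyclobuta[a]inden-6-ol
Product: 17 (2S,2aR,7aS)-3-bromo-2-(3,4-diisopropoxyphenyl)-4-methoxy-1,1-dimethyl-2,2a,7,7a-tetrahydro-1H-cyclobuta[a]inden-6-ol
Conditions: NBS (1.0 equiv), MeCN–CH2Cl2, −40 °C
Reagents that add atoms: N-bromosuccinimide O=C1CCC(=O)N1Br
Why: Electrophilic aromatic bromination of the free phenol ring should go para to the hydroxyl and ortho to the methoxy (C3), because C5 between the two oxygens is the least reactive site of a resorcinol derivative and the phenol ring far outpaces the dialkoxyphenyl ring at low temperature.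

**Step 11**
Reactants: 17 (2S,2aR,7aS)-3-bromo-2-(3,4-diisopropoxyphenyl)-4-methoxy-1,1-dimethyl-2,2a,7,7a-tetrahydro-1H-cyclobuta[a]inden-6-ol; 18 1-bromo-3-methylbut-2-ene (prenyl bromide)
Product: 20 (2S,2aR,7aS)-2-(3,4-diisopropoxyphenyl)-4-methoxy-1,1-dimethyl-3-(3-methylbut-2-en-1-yl)-2,2a,7,7a-tetrahydro-1H-cyclobuta[a]inden-6-ol, via dilithio species 19 (not isolated)
Conditions: t-BuLi (3.1 equiv), THF, −78 °C; CuBr·SMe2 (10 mol %), 18, −78 → 0 °C; aq NH4Cl
Reagents that add atoms: none
Why: Deprotonation of the phenol followed by bromine–lithium exchange gives the C3 aryllithium, which is allylated at the primary carbon of prenyl bromide under copper catalysis (allylic substitution by an arylmetal), the lithium phenoxide being a poor O-nucleophile in cold THF.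

**Step 12**
Reactants: 20 (2S,2aR,7aS)-2-(3,4-diisopropoxyphenyl)-4-methoxy-1,1-dimethyl-3-(3-methylbut-2-en-1-yl)-2,2a,7,7a-tetrahydro-1H-cyclobuta[a]inden-6-ol
Product: 21 4-[(2S,2aR,7aS)-6-hydroxy-4-methoxy-1,1-dimethyl-3-(3-methylbut-2-en-1-yl)-2,2a,7,7a-tetrahydro-1H-cyclobuta[a]inden-2-yl]benzene-1,2-diol
Conditions: BCl3 (1 M in CH2Cl2), CH2Cl2, −78 → −20 °C; MeOH then H2O
Reagents that add atoms: none
Why: BCl3 bound to the catechol ether oxygens removes the secondary isopropyl groups as 2-chloropropane at low temperature while the unchelated aryl methyl ether is stable (selective Lewis acid dealkylation), and the short cold exposure is meant to spare the trisubstituted alkene.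

**Compound list**
1 | 3,3-dimethylpent-4-enoic acid | C=CC(C)(C)CC(=O)O | starting material
2 | tert-butyl 3,3-dimethylpent-4-enoate | C=CC(C)(C)CC(=O)OC(C)(C)C | intermediate
3 | 1-bromo-3,5-dimethoxybenzene | COc1cc(Br)cc(OC)c1 | starting material
4 | tert-butyl (E)-5-(3,5-dimethoxyphenyl)-3,3-dimethylpent-4-enoate | CC(C)(C)OC(=O)CC(C)(C)/C=C/c1cc(OC)cc(OC)c1 | intermediate
5 | tert-butyl (E)-5-(3,5-dimethoxyphenyl)-3,3-dimethyl-2-(2,2,2-trifluoroacetyl)pent-4-enoate (racemic at C2, not isolated) | CC(C)(C)OC(=O)C(C(=O)C(F)(F)F)C(C)(C)/C=C/c1cc(OC)cc(OC)c1 | intermediate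
6 | tert-butyl (E)-2-diazo-5-(3,5-dimethoxyphenyl)-3,3-dimethylpent-4-enoate | CC(C)(C)OC(=O)C(=[N+]=[N-])C(C)(C)/C=C/c1cc(OC)cc(OC)c1 | intermediate
7 | 4-bromocatechol (4-bromobenzene-1,2-diol) | Oc1ccc(Br)cc1O | starting material
8 | 4-bromo-1,2-diisopropoxybenzene | CC(C)Oc1ccc(Br)cc1OC(C)C | intermediate
9 | (3,4-diisopropoxyphenyl)magnesium bromide | Br[Mg]c1ccc(OC(C)C)c(OC(C)C)c1 | intermediate
10 | tert-butyl (1R,2R,3R)-2-(3,5-dimethoxyphenyl)-4,4-dimethylbicyclo[1.1.0]butane-1-carboxylate (aryl exo, not isolated) | CC(C)(C)OC(=O)[C@]12C(C)(C)[C@H]1[C@@H]2c1cc(OC)cc(OC)c1 | intermediate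
11 | bromomagnesium ester enolate at C1 of the 2,3-trans-3-(3,4-diisopropoxyphenyl)-2-(3,5-dimethoxyphenyl)-4,4-dimethylcyclobutane (C2, C3 as in 12, not isolated) | CC(C)(C)OC(O[Mg]Br)=C1[C@@H](c2cc(OC)cc(OC)c2)[C@H](c2ccc(OC(C)C)c(OC(C)C)c2)C1(C)C | intermediate
12 | tert-butyl (1S,2S,3S)-3-(3,4-diisopropoxyphenyl)-2-(3,5-dimethoxyphenyl)-4,4-dimethylcyclobutane-1-carboxylate (1,2-cis, 2,3-trans) | COc1cc(OC)cc(c1)[C@@H]1[C@H](C(=O)OC(C)(C)C)C(C)(C)[C@H]1c1ccc(OC(C)C)c(OC(C)C)c1 | intermediate
13 | (1S,2S,3S)-3-(3,4-diisopropoxyphenyl)-2-(3,5-dimethoxyphenyl)-4,4-dimethylcyclobutane-1-carboxylic acid (not isolated) | COc1cc(OC)cc(c1)[C@@H]1[C@H](C(=O)O)C(C)(C)[C@H]1c1ccc(OC(C)C)c(OC(C)C)c1 | intermediate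
14 | (2S,2aS,7aS)-2-(3,4-diisopropoxyphenyl)-4,6-dimethoxy-1,1-dimethyl-1,2,2a,7a-tetrahydro-7H-cyclobuta[a]inden-7-one | COc1cc(OC)c2c(c1)[C@@H]1[C@H](C2=O)C(C)(C)[C@H]1c1ccc(OC(C)C)c(OC(C)C)c1 | intermediate
15 | (2S,2aS,7aS)-2-(3,4-diisopropoxyphenyl)-6-hydroxy-4-methoxy-1,1-dimethyl-1,2,2a,7a-tetrahydro-7H-cyclobuta[a]inden-7-one | COc1cc(O)c2c(c1)[C@@H]1[C@H](C2=O)C(C)(C)[C@H]1c1ccc(OC(C)C)c(OC(C)C)c1 | intermediate
16 | (2S,2aR,7aS)-2-(3,4-diisopropoxyphenyl)-4-methoxy-1,1-dimethyl-2,2a,7,7a-tetrahydro-1H-cyclobuta[a]inden-6-ol | COc1cc(O)c2c(c1)[C@@H]1[C@H](C2)C(C)(C)[C@H]1c1ccc(OC(C)C)c(OC(C)C)c1 | intermediate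
17 | (2S,2aR,7aS)-3-bromo-2-(3,4-diisopropoxyphenyl)-4-methoxy-1,1-dimethyl-2,2a,7,7a-tetrahydro-1H-cyclobuta[a]inden-6-ol | COc1cc(O)c2c(c1Br)[C@@H]1[C@H](C2)C(C)(C)[C@H]1c1ccc(OC(C)C)c(OC(C)C)c1 | intermediate
18 | 1-bromo-3-methylbut-2-ene (prenyl bromide) | CC(C)=CCBr | starting material
19 | lithium (2S,2aR,7aS)-2-(3,4-diisopropoxyphenyl)-3-lithio-4-methoxy-1,1-dimethyl-2,2a,7,7a-tetrahydro-1H-cyclobuta[a]inden-6-olate (not isolated) | COc1cc(O[Li])c2c(c1[Li])[C@@H]1[C@H](C2)C(C)(C)[C@H]1c1ccc(OC(C)C)c(OC(C)C)c1 | intermediate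
20 | (2S,2aR,7aS)-2-(3,4-diisopropoxyphenyl)-4-methoxy-1,1-dimethyl-3-(3-methylbut-2-en-1-yl)-2,2a,7,7a-tetrahydro-1H-cyclobuta[a]inden-6-ol | COc1cc(O)c2c(c1CC=C(C)C)[C@@H]1[C@H](C2)C(C)(C)[C@H]1c1ccc(OC(C)C)c(OC(C)C)c1 | intermediate
21 | 4-[(2S,2aR,7aS)-6-hydroxy-4-methoxy-1,1-dimethyl-3-(3-methylbut-2-en-1-yl)-2,2a,7,7a-tetrahydro-1H-cyclobuta[a]inden-2-yl]benzene-1,2-diol (CNP0236667.1) | COc1cc(O)c2c(c1CC=C(C)C)[C@@H]1[C@H](C2)C(C)(C)[C@H]1c1ccc(O)c(O)c1 | target

Total step count: 12. Longest linear sequence: 10 steps (steps 1–3 and 6–12); the aryl Grignard branch (steps 4–5) joins at step 6.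

**Steps most likely to fail**

Step 6. The arylcopper may approach C2 too slowly because the endo methyl of the CMe2 bridge lies close to its line of attack, so the strained intermediate decomposes instead. The fallback sets out from bicyclobutane 10, made by the rhodium stage alone and used crude. HBr (1 equiv, Et2O, −40 °C) would add across the central bond, the small bromide entering at C2, to give tert-butyl 3-bromo-2-(3,5-dimethoxyphenyl)-4,4-dimethylcyclobutane-1-carboxylate F1 (aryl-bearing carbon as in 12, the other two centres as formed). Iron-catalysed Kumada coupling of this secondary bromide with 9 (FeCl3, TMEDA, THF, 0 °C, slow addition) goes through a cyclobutyl radical that should accept the aryl group trans to the neighbouring ring-A aryl. It would give the cyclobutane ester as a mixture at the ester carbon, represented by the trans ester tert-butyl (1R,2S,3S)-3-(3,4-diisopropoxyphenyl)-2-(3,5-dimethoxyphenyl)-4,4-dimethylcyclobutane-1-carboxylate F2. Enolisation with LDA at −78 °C and quenching with BHT would then converge on 12.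

Step 11. Bromine–lithium exchange at the doubly ortho-substituted C3 may be incomplete, the aryllithium may be protonated, or allylation may occur through the tertiary carbon of the prenyl unit. The fallback sets out from 17 and returns at 20 without new intermediates: Stille coupling with tributyl(3-methylbut-2-en-1-yl)stannane (Pd2(dba)3, P(t-Bu)3, CsF, dioxane, 100 °C) forms the C3–prenyl bond by palladium catalysis and tolerates the free phenol.

Step 12. Hydrochlorination of the prenyl alkene, or its Lewis acid cyclisation onto the C4 oxygen, may compete with isopropyl cleavage. The fallback sets out from 17 and returns at 21, so the alkene never meets BCl3. BCl3 (CH2Cl2, −78 → 0 °C) on 17 would give (2S,2aR,7aS)-4-(3-bromo-6-hydroxy-4-methoxy-1,1-dimethyl-2,2a,7,7a-tetrahydro-1H-cyclobuta[a]inden-2-yl)benzene-1,2-diol F3. Silylation (TBSCl, imidazole, DMF) would give its tris(tert-butyldimethylsilyl) ether F4. Bromine–lithium exchange (t-BuLi, THF, −78 °C), CuBr·SMe2 and prenyl bromide 18 would give the C3-prenylated tris-silyl ether F5. Buffered fluoride (TBAF, AcOH, THF, 0 °C) would then release 21.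

**Further compounds**
F1 | step 6 | tert-butyl 3-bromo-2-(3,5-dimethoxyphenyl)-4,4-dimethylcyclobutane-1-carboxylate (aryl-bearing carbon as in 12; C1 and C3 as formed) | COc1cc(OC)cc(c1)[C@@H]1C(C(=O)OC(C)(C)C)C(C)(C)C1Br
F2 | step 6 | tert-butyl (1R,2S,3S)-3-(3,4-diisopropoxyphenyl)-2-(3,5-dimethoxyphenyl)-4,4-dimethylcyclobutane-1-carboxylate | COc1cc(OC)cc(c1)[C@@H]1[C@@H](C(=O)OC(C)(C)C)C(C)(C)[C@H]1c1ccc(OC(C)C)c(OC(C)C)c1
F0 | step 11 | none | none
F3 | step 12 | (2S,2aR,7aS)-4-(3-bromo-6-hydroxy-4-methoxy-1,1-dimethyl-2,2a,7,7a-tetrahydro-1H-cyclobuta[a]inden-2-yl)benzene-1,2-diol | COc1cc(O)c2c(c1Br)[C@@H]1[C@H](C2)C(C)(C)[C@H]1c1ccc(O)c(O)c1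
F4 | step 12 | tris(tert-butyldimethylsilyl) ether of F3 | COc1cc(O[Si](C)(C)C(C)(C)C)c2c(c1Br)[C@@H]1[C@H](C2)C(C)(C)[C@H]1c1ccc(O[Si](C)(C)C(C)(C)C)c(O[Si](C)(C)C(C)(C)C)c1
F5 | step 12 | tris(tert-butyldimethylsilyl) ether of 21 | COc1cc(O[Si](C)(C)C(C)(C)C)c2c(c1CC=C(C)C)[C@@H]1[C@H](C2)C(C)(C)[C@H]1c1ccc(O[Si](C)(C)C(C)(C)C)c(O[Si](C)(C)C(C)(C)C)c1
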